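**Retrosynthetic overview**
- The target comes from its 3',5'-diacetate by mild methanolysis. Both benzene rings are bought, and the furan is the only ring built, in the key step.
- The furan is opened at O1–C2 (cyclodehydration) and at C3–C3a. This gives 2-geranylresorcinol (nucleophilic C4) and the α-carbon of 3,5-diacetoxyacetophenone. That carbon is also a natural nucleophile, so it is used as its α-bromide, an enolonium equivalent.
- 2-Geranylresorcinol is symmetric, so its two ortho sites are identical. One annulation places geranyl at C7 and the free OH at C6 with no regiochemical choice.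
- 2-Geranylresorcinol comes from resorcinol bis-MOM ether by C2-lithiation and reaction with (E)-geranyl bromide, which supplies the E-alkene.

Assumption: the target has no stereocentre and is achiral. The only stereochemical task is to keep the (2E)-alkene, which is bought in with geranyl bromide.

**Step 1**
Reactants: 1 resorcinol (benzene-1,3-diol)
Product: 2 1,3-bis(methoxymethoxy)benzene
Conditions: NaH (2.4 equiv), MOMCl (2.4 equiv), DMF, 0 °C → rt
Reagents that add atoms: chloromethyl methyl ether (MOMCl), COCCl
Why: Williamson-type O-alkylation of the bis-phenoxide gives the bis-acetal, whose two OMOM groups are needed as cooperative directing groups in step 2.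

**Step 2**
Reactants: 2 1,3-bis(methoxymethoxy)benzene (1.15 equiv); 3 geranyl bromide [(2E)-1-bromo-3,7-dimethylocta-2,6-diene] (1.0 equiv)
Product: 6 2-[(2E)-3,7-dimethylocta-2,6-dien-1-yl]benzene-1,3-diol (2-geranylresorcinol), via 2-lithio bis-MOM arene 4 (not isolated), via 2-geranyl bis-MOM arene 5 (not isolated)
Conditions: n-BuLi (1.15 equiv), THF, 0 °C → rt; 3, −78 °C → rt; then MeOH, conc. HCl (to ca. 1 M), 40 °C, stopped by TLC
Reagents that add atoms: none
Why: Directed ortho-metalation occurs only at C2 between the two OMOM groups, SN2 at the primary allylic bromide keeps the E-alkene, and acid-catalysed transacetalisation to methanol frees both phenols in the same pot, with the slight excess of aryllithium consuming all of 3 so that no geranyl cation source meets the free resorcinol and the leftover 2 ends as water-soluble resorcinol.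

**Step 3**
Reactants: 7 3,5-diacetoxyacetophenone (5-acetylbenzene-1,3-diyl diacetate)
Product: 8 2-bromo-1-(3,5-diacetoxyphenyl)ethan-1-one [5-(bromoacetyl)benzene-1,3-diyl diacetate]
Conditions: Br2 (1.0 equiv), cat. HBr/AcOH, CHCl3, 0 °C → rt
Reagents that add atoms: bromine, BrBr
Why: Acid-catalysed α-bromination through the enol is selective for the methyl ketone because the acetates and the acyl group deactivate the ring, and it turns the nucleophilic α-carbon into an electrophilic one.

**Step 4 (key step)**
Reactants: 6 2-geranylresorcinol (1.5 equiv, excess recovered); 8 2-bromo-1-(3,5-diacetoxyphenyl)ethan-1-one (1.0 equiv)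
Product: 10 5-{7-[(2E)-3,7-dimethylocta-2,6-dien-1-yl]-6-hydroxy-1-benzofuran-2-yl}benzene-1,3-diyl diacetate, via C-phenacylated resorcinol ketone 9 (not isolated)
Conditions: neutral Al2O3 (Brockmann I, ca. 4 g/mmol), toluene, 110 °C, Ar
Reagents that add atoms: none
Why: This is the alumina-promoted ortho-C-phenacylation/cyclodehydration of an electron-rich phenol with an α-bromoketone (a known direct 2-arylbenzofuran annulation), in which the surface-bound phenoxide of 6 attacks the enolonium-equivalent CH2 of 8 through C4 (ortho to one OH, para to the other, identical to C6 by symmetry, so only one regioisomer) rather than through oxygen, the flanking OH then adds to the ketone of 9 and water is lost, and the large excess of neutral alumina binds HBr and water so that the geranyl chain and its E-alkene are left alone; no stereocentre is formed.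

**Step 5**
Reactants: 10 the benzofuran diacetate
Product: 11 mulberrofuran L, 5-{7-[(2E)-3,7-dimethylocta-2,6-dien-1-yl]-6-hydroxy-1-benzofuran-2-yl}benzene-1,3-diol
Conditions: K2CO3 (20 mol %), degassed MeOH, rt; aq. NH4Cl work-up
Reagents that add atoms: none
Why: Zemplén-type transesterification of aryl acetates is fast, acid-free and harmless to the benzofuran and the diene, and it also converges any acetyl-migrated or partly deacetylated material from step 4 onto the single triol.

**Compound list**
1 | resorcinol | Oc1cccc(O)c1 | starting material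
2 | 1,3-bis(methoxymethoxy)benzene | COCOc1cccc(OCOC)c1 | intermediate
3 | geranyl bromide, (2E) | CC(C)=CCC/C(C)=C/CBr | starting material
4 | 2-lithio-1,3-bis(methoxymethoxy)benzene | [Li]c1c(OCOC)cccc1OCOC | intermediate
5 | 2-[(2E)-geranyl]-1,3-bis(methoxymethoxy)benzene | CC(C)=CCC/C(C)=C/Cc1c(OCOC)cccc1OCOC | intermediate
6 | 2-[(2E)-geranyl]benzene-1,3-diol | CC(C)=CCC/C(C)=C/Cc1c(O)cccc1O | intermediate
7 | 3,5-diacetoxyacetophenone | CC(=O)c1cc(OC(C)=O)cc(OC(C)=O)c1 | starting material
8 | 2-bromo-1-(3,5-diacetoxyphenyl)ethan-1-one | O=C(CBr)c1cc(OC(C)=O)cc(OC(C)=O)c1 | intermediate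
9 | 1-(3,5-diacetoxyphenyl)-2-{3-[(2E)-geranyl]-2,4-dihydroxyphenyl}ethan-1-one | CC(C)=CCC/C(C)=C/Cc1c(O)ccc(CC(=O)c2cc(OC(C)=O)cc(OC(C)=O)c2)c1O | intermediate
10 | 5-{7-[(2E)-geranyl]-6-hydroxybenzofuran-2-yl}benzene-1,3-diyl diacetate | CC(C)=CCC/C(C)=C/Cc1c(O)ccc2cc(-c3cc(OC(C)=O)cc(OC(C)=O)c3)oc12 | intermediate
11 | mulberrofuran L | CC(C)=CCC/C(C)=C/Cc1c(O)ccc2cc(-c3cc(O)cc(O)c3)oc12 | target

**Total step count:** 5. **Longest linear sequence:** 4 (steps 1, 2, 4, 5).

**Three steps most likely to fail**

**Step 4.** There are three risks.
- O-phenacylation could compete, and it would lead to the 3-aryl isomer.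
- Surface HBr could hydrobrominate the geranyl chain or close it onto the ortho phenol as a chroman.
- A second annulation could occur at C5.

The fallback keeps the same bond and the same electrophilic α-carbon but gives it to an aryl-metal instead of a free phenol. It sets out from 5 and 8. Compound 5 is taken out of step 2 by an aq. NH4Cl quench before any acid is added.
- n-BuLi in THF at 0 °C lithiates the only position of 5 still ortho to an OMOM group, giving the 4-lithio arene F1.
- ZnCl2 converts F1 into the arylzinc chloride F2.
- A Ni-catalysed Negishi arylation of the α-bromoketone (NiCl2·glyme with a bipyridine-type ligand, THF/DMA, −20 °C → rt) gives the protected α-aryl ketone F3.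
- HCl/MeOH at 40 °C then removes both MOM groups, closes and dehydrates the furan, and methanolyses the acetates. The fallback comes back to the route at 11.

**Step 2.** The risks are some SN2' attack on the allylic bromide and, above all, acid-induced chroman formation while the MOM groups come off next to the geranyl chain. The fallback uses no acid and no protecting group, and builds the resorcinol by aromatisation. It sets out from 3.
- Cyclohexane-1,3-dione is C-alkylated with 3 (aq. KOH, cat. Cu powder, rt) to give 2-geranylcyclohexane-1,3-dione F4.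
- LDA (2.3 equiv)/TMSCl in THF at −78 °C gives the 1,3-bis(trimethylsilyloxy)cyclohexa-1,3-diene F5.
- DDQ (1.0 equiv, 0 °C; dehydrogenation of a silyl dienol ether) aromatises F5 to the bis-TMS ether of 2-geranylresorcinol F6.
- Catalytic K2CO3 in MeOH cleaves the TMS groups. The fallback comes back to the route at 6.

**Step 3.** The risks are over-bromination to the α,α-dibromide and HBr-induced loss of acetate. The fallback replaces halogenation by hypervalent-iodine oxidation. It sets out from 7.
- Koser's reagent [PhI(OH)OTs] in MeCN at reflux passes through the iodine(III) enolonium species to the α-tosyloxy ketone F7.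
- F7 is used in place of 8 under the step 4 conditions, where no HBr is formed. It passes through the same ketone 9, and the fallback comes back to the route at 10.

**Further compounds**
F1 | step 4 | 4-lithio-2-[(2E)-geranyl]-1,3-bis(methoxymethoxy)benzene | CC(C)=CCC/C(C)=C/Cc1c(OCOC)ccc([Li])c1OCOC
F2 | step 4 | {3-[(2E)-geranyl]-2,4-bis(methoxymethoxy)phenyl}zinc chloride | CC(C)=CCC/C(C)=C/Cc1c(OCOC)ccc([Zn]Cl)c1OCOC
F3 | step 4 | 1-(3,5-diacetoxyphenyl)-2-{3-[(2E)-geranyl]-2,4-bis(methoxymethoxy)phenyl}ethan-1-one | CC(C)=CCC/C(C)=C/Cc1c(OCOC)ccc(CC(=O)c2cc(OC(C)=O)cc(OC(C)=O)c2)c1OCOC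
F4 | step 2 | 2-[(2E)-geranyl]cyclohexane-1,3-dione | CC(C)=CCC/C(C)=C/CC1C(=O)CCCC1=O
F5 | step 2 | 2-[(2E)-geranyl]-1,3-bis(trimethylsilyloxy)cyclohexa-1,3-diene | CC(C)=CCC/C(C)=C/CC1=C(O[Si](C)(C)C)CCC=C1O[Si](C)(C)C
F6 | step 2 | 2-[(2E)-geranyl]-1,3-bis(trimethylsilyloxy)benzene | CC(C)=CCC/C(C)=C/Cc1c(O[Si](C)(C)C)cccc1O[Si](C)(C)C
F7 | step 3 | 2-(3,5-diacetoxyphenyl)-2-oxoethyl 4-methylbenzenesulfonate | Cc1ccc(cc1)S(=O)(=O)OCC(=O)c1cc(OC(C)=O)cc(OC(C)=O)c1
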